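**Retrosynthetic overview**
1. Feature: the oxygens on C5 and C8 of ring A are para to each other. Drawn as a C5/C8 quinone with the C4 acyl group on C4a, ring A has a single C–H carbon, C8a. It is activated by both C5=O and C4=O, and it is the carbon that must carry O1.
2. Ring C is closed last, at C8a–O1: 5,8-dihydroxyflavone 15 ⇐ acylquinone 13 ⇐ (anode, −2 e⁻/−2 H⁺) hydroquinone diketone 12. Rings A and B come in as ready-made arenes.
3. 12 ⇐ C2–C3 bond: C-acylation of the lithium polyanion of acetophenone 7 with acid chloride 10, which is made from isovanillic acid 8.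
4. 7 ⇐ 2,3,4-trihydroxyacetophenone 1 by 4-O-methylation, 3-O-benzylation and persulfate hydroxylation of the free carbon opposite the 2-OH.
5. End game: 8-O-methylation next to the hydrogen-bonded 5-OH, then hydrogenolysis of both benzyl ethers.

Key step: step 7

Remark on the chemistry: the target is planar and has no stereogenic unit, so there is no enantiomer to select and no SMILES below carries a stereodescriptor.

**Step 1**
Reactants: 1 2,3,4-trihydroxyacetophenone
Product: 3 1-(2,3-dihydroxy-4-methoxyphenyl)ethanone, via cyclic borate 2 (not isolated)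
Conditions: Na2B4O7·10H2O, H2O, rt; then Me2SO4, aq NaOH, rt; then HCl to pH 1
Reagents that add atoms: dimethyl sulfate, COS(=O)(=O)OC
Why: Williamson-type O-methylation under borate masking, in which the 2,3-diol is tied up as a cyclic borate and the 2-OH is hydrogen-bonded to the acetyl group anyway, so only the 4-phenoxide (para to the carbonyl, the most acidic site) is alkylated.

**Step 2**
Reactants: 3 1-(2,3-dihydroxy-4-methoxyphenyl)ethanone; 4 benzyl bromide
Product: 5 1-(3-benzyloxy-2-hydroxy-4-methoxyphenyl)ethanone
Conditions: BnBr (1.05 equiv), K2CO3 (1.1 equiv), acetone, reflux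
Reagents that add atoms: benzyl bromide (4), BrCc1ccccc1
Why: Williamson etherification with one equivalent of halide, which should go to the 3-OH because the 2-OH is held in a six-membered hydrogen bond to the acetyl oxygen and is a poor nucleophile.

**Step 3**
Reactants: 5 1-(3-benzyloxy-2-hydroxy-4-methoxyphenyl)ethanone
Product: 7 1-(3-benzyloxy-2,5-dihydroxy-4-methoxyphenyl)ethanone, via aryl sulfate 6 (not isolated)
Conditions: K2S2O8 (1.1 equiv), aq KOH, pyridine, 10–20 °C; HCl to pH 4, Et2O wash (returns unchanged 5); then 2 M HCl, 80 °C, N2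
Reagents that add atoms: potassium peroxodisulfate, [K+].[K+].[O-]S(=O)(=O)OOS(=O)(=O)[O-]
Why: Elbs persulfate oxidation, in which the phenolate attacks the peroxide oxygen through its free para carbon C5 (further activated by the ortho methoxy group) and the aryl sulfate is then hydrolysed by warm dilute acid that should leave a benzyl aryl ether intact.

**Step 4**
Reactants: 8 isovanillic acid (3-hydroxy-4-methoxybenzoic acid); 4 benzyl bromide
Product: 9 3-benzyloxy-4-methoxybenzoic acid
Conditions: BnBr (1.3 equiv), 2 M aq NaOH (2.5 equiv), EtOH, reflux; then HCl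
Reagents that add atoms: benzyl bromide (4), BrCc1ccccc1
Why: Williamson etherification of the dianion, whose phenoxide is a far better nucleophile than its carboxylate in aqueous ethanol.

**Step 5**
Reactants: 9 3-benzyloxy-4-methoxybenzoic acid
Product: 10 3-benzyloxy-4-methoxybenzoyl chloride
Conditions: (COCl)2 (1.3 equiv), cat. DMF, CH2Cl2, 0 °C to rt; evaporate and use crude
Reagents that add atoms: oxalyl chloride, O=C(Cl)C(=O)Cl
Why: standard DMF-catalysed acid chloride formation under conditions that do not touch aryl methyl or benzyl ethers.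

**Step 6**
Reactants: 7 1-(3-benzyloxy-2,5-dihydroxy-4-methoxyphenyl)ethanone; 10 3-benzyloxy-4-methoxybenzoyl chloride
Product: 12 1-(3-benzyloxy-2,5-dihydroxy-4-methoxyphenyl)-3-(3-benzyloxy-4-methoxyphenyl)propane-1,3-dione, via trilithium salt 11 (not isolated)
Conditions: LiHMDS (4.2 equiv), THF, −78 to −10 °C, Ar; 10 (1.0 equiv), −78 °C to rt; cold degassed 1 M HCl
Reagents that add atoms: none
Why: Claisen-type C-acylation of a hydroxyacetophenone polyanion (the direct variant of the Baker–Venkataraman diketone synthesis), in which the enolate carbon is the most nucleophilic site of the trianion and the fourth equivalent of base stores the product as its unreactive diketonate.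

**Step 7**
Reactants: 12 1-(3-benzyloxy-2,5-dihydroxy-4-methoxyphenyl)-3-(3-benzyloxy-4-methoxyphenyl)propane-1,3-dione
Product: 15 6-benzyloxy-2-(3-benzyloxy-4-methoxyphenyl)-5,8-dihydroxy-7-methoxychromen-4-one, via acylquinone 13 (not isolated), via flavonequinone 14 (not isolated)
Conditions: graphite-felt anode, Pt cathode, divided cell, constant potential ca. +0.45 V vs Ag/AgCl (about 0.1 V beyond the first anodic wave of 12), 12 at 3 mM, MeCN/0.2 M aq NaOAc–AcOH buffer pH 5.5 (3:1), Ar, 10 °C, until 12 is consumed (2–4 F/mol); then aq Na2S2O4, rt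
Reagents that add atoms: none
Why: Proposed new method: at the carbon anode the 2,5-hydroquinone of 12 loses two electrons and two protons (taken up by acetate) to give acylquinone 13, whose only hydrogen-bearing ring carbon, the future C8a, is the β-carbon of both the C5 quinone carbonyl and the exocyclic C4 ketone. After rotation about C3–C4 the buffered diketone enol(ate) adds through the oxygen on C2 to C8a in a 6-endo-trig oxa-Michael closure of ring C (new bond C8a–O1), and loss of the C8a proton re-aromatises ring A to the 5,8-diol 15. The closest known reaction types are the anodic EC/ECEC couplings of hydroquinones and catechols with 1,3-dicarbonyl nucleophiles in acetate buffer and the conjugate addition of heteroatom nucleophiles to C3 of 2-acyl-1,4-benzoquinones, whereas an intramolecular O-closure of this kind to a chromone has not been shown. Chemoselectivity rests on the potential, which is held just past the first wave and so lies far below the oxidation of the acyl-substituted dialkoxy ring B, the benzyl ethers and the diketone enolate. Site selectivity is built into 13: attack by C3 would give a four-membered ring, 1,2-addition of the enol oxygen to C5=O is reversible and unproductive, O5 as a carbonyl cannot condense with C2 (so the ordinary cyclodehydration to the 8-benzyloxy-6-hydroxy isomer is switched off), and millimolar dilution keeps intermolecular C-alkylation by C3 of a second molecule slow. Because 15 should be oxidised about as easily as 12, part of it is expected to pass on to the fully substituted flavonequinone 14, which the dithionite quench brings back to 15, and no stereocentre is formed.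

**Step 8**
Reactants: 15 6-benzyloxy-2-(3-benzyloxy-4-methoxyphenyl)-5,8-dihydroxy-7-methoxychromen-4-one
Product: 16 6-benzyloxy-2-(3-benzyloxy-4-methoxyphenyl)-5-hydroxy-7,8-dimethoxychromen-4-one
Conditions: MeI (1.1 equiv), K2CO3 (1.2 equiv), acetone, reflux, Ar
Reagents that add atoms: iodomethane, CI
Why: chelation-controlled partial Williamson methylation, a standard operation on 5,8-dihydroxyflavones, in which the 5-OH bonded to the C4 carbonyl stays unreactive towards one equivalent of halide and weak base while the free 8-OH is alkylated.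

**Step 9**
Reactants: 16 6-benzyloxy-2-(3-benzyloxy-4-methoxyphenyl)-5-hydroxy-7,8-dimethoxychromen-4-one
Product: 17 5,6,3'-trihydroxy-7,8,4'-trimethoxyflavone (5,6-dihydroxy-2-(3-hydroxy-4-methoxyphenyl)-7,8-dimethoxychromen-4-one)
Conditions: H2 (1 atm), 10% Pd/C, THF–MeOH 1:1, rt
Reagents that add atoms: none
Why: catalytic hydrogenolysis of the two benzyl aryl ethers, under which the C2=C3 bond of the flavone (part of an aryl-conjugated vinylogous ester) and the methyl ethers are expected to persist.

**Compound list**
1 | 2,3,4-trihydroxyacetophenone | CC(=O)c1ccc(O)c(O)c1O | starting material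
2 | sodium 2,3-O-borate complex of 1 (4-acetyl-2,2,7-trihydroxy-1,3,2-benzodioxaborol-2-uide, sodium salt) | CC(=O)c1ccc(O)c2O[B-](O)(O)Oc12.[Na+] | intermediate
3 | 1-(2,3-dihydroxy-4-methoxyphenyl)ethanone | CC(=O)c1ccc(OC)c(O)c1O | intermediate
4 | benzyl bromide | BrCc1ccccc1 | starting material
5 | 1-(3-benzyloxy-2-hydroxy-4-methoxyphenyl)ethanone | CC(=O)c1ccc(OC)c(OCc2ccccc2)c1O | intermediate
6 | potassium 5-acetyl-3-benzyloxy-4-hydroxy-2-methoxyphenyl sulfate | CC(=O)c1cc(OS(=O)(=O)[O-])c(OC)c(OCc2ccccc2)c1O.[K+] | intermediate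
7 | 1-(3-benzyloxy-2,5-dihydroxy-4-methoxyphenyl)ethanone | CC(=O)c1cc(O)c(OC)c(OCc2ccccc2)c1O | intermediate
8 | isovanillic acid | COc1ccc(C(=O)O)cc1O | starting material
9 | 3-benzyloxy-4-methoxybenzoic acid | COc1ccc(C(=O)O)cc1OCc1ccccc1 | intermediate
10 | 3-benzyloxy-4-methoxybenzoyl chloride | COc1ccc(C(=O)Cl)cc1OCc1ccccc1 | intermediate
11 | trilithium salt of 7 (bis-phenoxide enolate) | C=C([O-])c1cc([O-])c(OC)c(OCc2ccccc2)c1[O-].[Li+].[Li+].[Li+] | intermediate
12 | 1-(3-benzyloxy-2,5-dihydroxy-4-methoxyphenyl)-3-(3-benzyloxy-4-methoxyphenyl)propane-1,3-dione (largely enolised) | COc1ccc(C(=O)CC(=O)c2cc(O)c(OC)c(OCc3ccccc3)c2O)cc1OCc1ccccc1 | intermediate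
13 | 6-benzyloxy-2-[3-(3-benzyloxy-4-methoxyphenyl)-3-oxopropanoyl]-5-methoxy-1,4-benzoquinone | COc1ccc(C(=O)CC(=O)C2=CC(=O)C(OC)=C(OCc3ccccc3)C2=O)cc1OCc1ccccc1 | intermediate
14 | 6-benzyloxy-2-(3-benzyloxy-4-methoxyphenyl)-7-methoxychromene-4,5,8-trione | COc1ccc(C2=CC(=O)C3=C(O2)C(=O)C(OC)=C(OCc4ccccc4)C3=O)cc1OCc1ccccc1 | intermediate
15 | 6-benzyloxy-2-(3-benzyloxy-4-methoxyphenyl)-5,8-dihydroxy-7-methoxychromen-4-one | COc1ccc(-c2cc(=O)c3c(O)c(OCc4ccccc4)c(OC)c(O)c3o2)cc1OCc1ccccc1 | intermediate
16 | 6-benzyloxy-2-(3-benzyloxy-4-methoxyphenyl)-5-hydroxy-7,8-dimethoxychromen-4-one | COc1ccc(-c2cc(=O)c3c(O)c(OCc4ccccc4)c(OC)c(OC)c3o2)cc1OCc1ccccc1 | intermediate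
17 | 5,6,3'-trihydroxy-7,8,4'-trimethoxyflavone | COc1ccc(-c2cc(=O)c3c(O)c(O)c(OC)c(OC)c3o2)cc1O | target

**Total step count:** 9. **Longest linear sequence:** 7 (steps 1, 2, 3, 6, 7, 8, 9).

**Steps most likely to fail**

1. Step 7.
   - Risk: the O-closure may lose to intermolecular C–C Michael coupling between the quinone and the diketone carbon of a second molecule. It may also lose to hydration of the acylquinone or to decay of the over-oxidised quinone before the quench. Polymer films may passivate the anode.
   - Fallback: known chemistry makes the same C8a–O1 bond by O-arylation instead of oxidation. It sets out from 7 (with 10) and comes back at 16.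
   - The free 5-hydroxyl of 7 is methylated (MeI, K2CO3, acetone, Ar; the chelated 2-OH stays) to give 1-(3-benzyloxy-2-hydroxy-4,5-dimethoxyphenyl)ethanone F1.
   - NBS in MeCN at 0 °C brominates the only free ring position to give 1-(3-benzyloxy-6-bromo-2-hydroxy-4,5-dimethoxyphenyl)ethanone F2.
   - The lithium dianion of this ketone (LiHMDS, THF) is C-acylated with 10 to give 1-(3-benzyloxy-6-bromo-2-hydroxy-4,5-dimethoxyphenyl)-3-(3-benzyloxy-4-methoxyphenyl)propane-1,3-dione F3.
   - A copper-catalysed intramolecular Ullmann-type O-arylation of the diketone enolate (CuI, 1,10-phenanthroline, K2CO3, DMF, 100 °C) closes ring C at the brominated carbon. This gives 16 directly, so the electrolysis and the 8-O-methylation are both bypassed.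

2. Step 3.
   - Risk: the persulfate oxidation may stall at low conversion, over-oxidise the electron-rich phenolate to tars, or lose part of the benzyl ether during the acid hydrolysis of the sulfate ester.
   - Fallback: halogenation, borylation and oxidation replace the direct C–H hydroxylation. It sets out from 5 and comes back at 7.
   - NBS in MeCN brominates para to the phenol to give 1-(3-benzyloxy-5-bromo-2-hydroxy-4-methoxyphenyl)ethanone F4.
   - Miyaura borylation (B2pin2, Pd(dppf)Cl2, KOAc, dioxane, 90 °C) gives 1-[3-benzyloxy-2-hydroxy-4-methoxy-5-(4,4,5,5-tetramethyl-1,3,2-dioxaborolan-2-yl)phenyl]ethanone F5.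
   - Mild oxidation of the boronate (NaBO3·4H2O, THF/H2O, rt) gives 7.

3. Step 6.
   - Risk: O-acylation of the 5-phenoxide, double acylation, or air oxidation of the hydroquinone polyanion may compete with C-acylation.
   - Fallback: the classical ester-transfer sequence is used instead of direct C-acylation. It sets out from 7 and 10 and comes back at 12.
   - Both hydroxyls are aroylated with 10 (2.2 equiv, pyridine, rt) to give 2-acetyl-6-benzyloxy-5-methoxy-1,4-phenylene bis(3-benzyloxy-4-methoxybenzoate) F6.
   - Baker–Venkataraman rearrangement (KOH, pyridine, 50 °C) moves the aroyl group ortho to the acetyl onto the methyl carbon. This gives 3-benzyloxy-5-[3-(3-benzyloxy-4-methoxyphenyl)-3-oxopropanoyl]-4-hydroxy-2-methoxyphenyl 3-benzyloxy-4-methoxybenzoate F7.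
   - Saponification of the remaining aryl ester (LiOH, degassed THF/H2O, 0 °C to rt, then cold acid) releases 12. The diketone is protected as its enolate during this step.

**Further compounds**
F1 | step 7 | 1-(3-benzyloxy-2-hydroxy-4,5-dimethoxyphenyl)ethanone | CC(=O)c1cc(OC)c(OC)c(OCc2ccccc2)c1O
F2 | step 7 | 1-(3-benzyloxy-6-bromo-2-hydroxy-4,5-dimethoxyphenyl)ethanone | CC(=O)c1c(Br)c(OC)c(OC)c(OCc2ccccc2)c1O
F3 | step 7 | 1-(3-benzyloxy-6-bromo-2-hydroxy-4,5-dimethoxyphenyl)-3-(3-benzyloxy-4-methoxyphenyl)propane-1,3-dione | COc1ccc(C(=O)CC(=O)c2c(Br)c(OC)c(OC)c(OCc3ccccc3)c2O)cc1OCc1ccccc1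
F4 | step 3 | 1-(3-benzyloxy-5-bromo-2-hydroxy-4-methoxyphenyl)ethanone | CC(=O)c1cc(Br)c(OC)c(OCc2ccccc2)c1O
F5 | step 3 | 1-[3-benzyloxy-2-hydroxy-4-methoxy-5-(4,4,5,5-tetramethyl-1,3,2-dioxaborolan-2-yl)phenyl]ethanone | CC(=O)c1cc(B2OC(C)(C)C(C)(C)O2)c(OC)c(OCc2ccccc2)c1O
F6 | step 6 | 2-acetyl-6-benzyloxy-5-methoxy-1,4-phenylene bis(3-benzyloxy-4-methoxybenzoate) | CC(=O)c1cc(OC(=O)c2ccc(OC)c(OCc3ccccc3)c2)c(OC)c(OCc2ccccc2)c1OC(=O)c1ccc(OC)c(OCc2ccccc2)c1
F7 | step 6 | 3-benzyloxy-5-[3-(3-benzyloxy-4-methoxyphenyl)-3-oxopropanoyl]-4-hydroxy-2-methoxyphenyl 3-benzyloxy-4-methoxybenzoate | COc1ccc(C(=O)CC(=O)c2cc(OC(=O)c3ccc(OC)c(OCc4ccccc4)c3)c(OC)c(OCc3ccccc3)c2O)cc1OCc1ccccc1
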